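**Retrosynthetic overview**
1. Target 22 ⇐ global hydrogenolysis of per-benzylated ester 21 ⇐ Steglich esterification of cyclobutane mono-acid 20 with benzyl-protected (S)-danshensu 6.
2. 20 ⇐ all-trans allyl/benzyl cyclobutane-1,3-diester 19 ⇐ base equilibration of the kinetic cyclobutane 18.
3. 18 ⇐ ring contraction of pyrrolidine 15 by stepwise (biradical) loss of N2 from a 1,1-diazene; this is the key step and the only event that forms the four-membered ring.
4. 15 ⇐ exo-selective asymmetric (3+2) assembly of aldimine 14 (from catechol-derived aldehyde 12 and allyl glycinate 13) with cinnamate 10 (from 4-iodophenol and acrylic acid).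
5. 6 ⇐ (S)-danshensu 5 ⇐ catechol + pyruvic acid (enzyme cascade). Ring order: pyrrolidine first, then cyclobutane.

Assumption: allyl glycinate (13) is used as the free base, liberated from its commercial hydrochloride just before step 7.

**Route**

Step 1
Reactants: 1 catechol; 2 pyruvic acid
Product: 5 (S)-danshensu [(2S)-3-(3,4-dihydroxyphenyl)-2-hydroxypropanoic acid], via L-DOPA 3 (not isolated), via 3,4-dihydroxyphenylpyruvic acid 4 (not isolated)
Conditions: tyrosine phenol-lyase, PLP, NH4Cl, pH 8, 30 °C, N2; then whole cells with L-amino acid deaminase, L-2-hydroxyisocaproate dehydrogenase and formate dehydrogenase, NAD+ (cat.), HCO2NH4, air, pH 7.5, 30 °C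
Reagents that add atoms: water O
Why: Reverse tyrosine phenol-lyase C–C coupling para to a catechol OH, then oxidative deamination and NADH-dependent ketoreduction in one pot; the L-specific 2-hydroxy-acid dehydrogenase reduces one face of keto acid 4 and sets the (S) carbinol centre.

Step 2
Reactants: 5 (S)-danshensu
Product: 6 benzyl (2S)-3-[3,4-bis(benzyloxy)phenyl]-2-hydroxypropanoate
Conditions: BnBr (3.3 equiv), K2CO3, DMF, rt
Reagents that add atoms: benzyl bromide BrCc1ccccc1
Why: Williamson/carboxylate O-alkylation; K2CO3 ionises only the acid and the two phenols, so the secondary alcohol stays free and the stereocentre is untouched.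

Step 3
Reactants: 7 4-iodophenol; 8 acrylic acid
Product: 9 (E)-4-hydroxycinnamic acid
Conditions: Pd(OAc)2 (2 mol %), Et3N, MeCN, 85 °C; acidic work-up
Reagents that add atoms: none
Why: Mizoroki–Heck reaction; syn insertion and syn β-hydride elimination give the E-alkene, and free OH and CO2H are tolerated.

Step 4
Reactants: 9 (E)-4-hydroxycinnamic acid
Product: 10 benzyl (2E)-3-[4-(benzyloxy)phenyl]prop-2-enoate
Conditions: BnBr (2.2 equiv), K2CO3, DMF, 60 °C
Reagents that add atoms: benzyl bromide BrCc1ccccc1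
Why: Double O-benzylation (phenoxide and carboxylate SN2) that leaves the E-alkene unchanged.

Step 5
Reactants: 1 catechol
Product: 11 1,2-bis(benzyloxy)benzene
Conditions: BnBr (2.2 equiv), K2CO3, acetone, reflux
Reagents that add atoms: benzyl bromide BrCc1ccccc1
Why: Williamson ether synthesis on both phenols.

Step 6
Reactants: 11 1,2-bis(benzyloxy)benzene
Product: 12 3,4-bis(benzyloxy)benzaldehyde
Conditions: Cl2CHOMe, SnCl4, CH2Cl2, −78 → 0 °C; then H2O
Reagents that add atoms: dichloromethyl methyl ether COC(Cl)Cl; water O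
Why: Rieche formylation (Friedel–Crafts type); the electrophile attacks para to one benzyloxy group, the only unhindered activated position, and hydrolysis releases the aldehyde.

Step 7
Reactants: 12 3,4-bis(benzyloxy)benzaldehyde; 13 allyl glycinate; 10 benzyl (2E)-3-[4-(benzyloxy)phenyl]prop-2-enoate
Product: 15 2-allyl 4-benzyl (2S,3S,4R,5R)-5-[3,4-bis(benzyloxy)phenyl]-3-[4-(benzyloxy)phenyl]pyrrolidine-2,4-dicarboxylate (exo adduct), via imine 14 (not isolated)
Conditions: 12 + 13, 4 Å MS, CH2Cl2, rt; filter, evaporate; then 10, AgN(SiMe3)2 (10 mol %), (S)-DTBM-SEGPHOS (10 mol %), toluene, 0 °C → rt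
Reagents that add atoms: none
Why: Catalytic asymmetric azomethine-ylide (3+2) cycloaddition (stepwise Michael–Mannich on the N,O-chelated silver enolate): the W-shaped ylide fixes 2,5-cis, the E-alkene fixes 3,4-trans, the bulky bisphosphine–silver amide favours the exo approach (C4 ester anti to the C2 and C5 substituents), and the ligand hand selects the (2S,3S,4R,5R) enantiomer (the mirror-image ligand is used if the first run shows the opposite sense).

Step 8
Reactants: 15 exo pyrrolidine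
Product: 18 1-allyl 3-benzyl (1R,2R,3R,4S)-2-[3,4-bis(benzyloxy)phenyl]-4-[4-(benzyloxy)phenyl]cyclobutane-1,3-dicarboxylate, via N-nitrosopyrrolidine 16 (not isolated), via 1,1-diazene 17 (not isolated)
Conditions: t-BuONO, toluene, rt; evaporate; then B2cat2 (1.5 equiv), toluene, 60 °C
Reagents that add atoms: none
Why: Proposed new method: diboron-mediated deoxygenation of an N-nitrosamine as a ring-contraction trigger — the nucleophilic nitroso oxygen of 16 binds B2cat2, a 1,2-boryl shift from boron to oxygen (as in diboron deoxygenation of amine N-oxides) expels 1,1-diazene 17, which loses N2 to a singlet benzylic/α-ester 1,4-biradical that closes faster than bond rotation, so both former N-bearing carbons keep their configuration; the closest known reactions are the iodonitrene-mediated pyrrolidine-to-cyclobutane contraction and the Overberger–Lombardino dithionite reduction of N-nitroso-2,5-diarylpyrrolidines.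

Step 9
Reactants: 18 kinetic cyclobutane
Product: 19 1-allyl 3-benzyl (1S,2R,3R,4S)-2-[3,4-bis(benzyloxy)phenyl]-4-[4-(benzyloxy)phenyl]cyclobutane-1,3-dicarboxylate (all-trans)
Conditions: t-Bu-P4 phosphazene base (10 mol %), THF, 0 °C → rt; then AcOH
Reagents that add atoms: none
Why: Thermodynamic epimerisation through the allyl ester enolate; the C1 ester, cis to both flanking aryl groups in 18, relaxes to the all-trans arrangement (C1 R → S), while the benzyl ester carbon is already trans to both neighbours and the aryl-bearing carbons have no acidic hydrogen.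

Step 10
Reactants: 19 all-trans diester
Product: 20 (1S,2R,3R,4S)-3-[(benzyloxy)carbonyl]-2-[3,4-bis(benzyloxy)phenyl]-4-[4-(benzyloxy)phenyl]cyclobutane-1-carboxylic acid
Conditions: Pd(PPh3)4 (5 mol %), morpholine, THF, rt
Reagents that add atoms: none
Why: Tsuji–Trost deallylation; zerovalent palladium ionises only the allyl ester and morpholine traps the allyl fragment, leaving benzyl groups and all stereocentres untouched.

Step 11
Reactants: 20 cyclobutane mono-acid; 6 benzyl (2S)-3-[3,4-bis(benzyloxy)phenyl]-2-hydroxypropanoate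
Product: 21 1-benzyl 3-[(2S)-1-(benzyloxy)-3-[3,4-bis(benzyloxy)phenyl]-1-oxopropan-2-yl] (1R,2R,3S,4S)-4-[3,4-bis(benzyloxy)phenyl]-2-[4-(benzyloxy)phenyl]cyclobutane-1,3-dicarboxylate
Conditions: DCC, DMAP (20 mol %), CH2Cl2, 0 °C → rt
Reagents that add atoms: none
Why: Steglich esterification; the acid carbon is already in its thermodynamically preferred configuration so activation cannot erode it, and the alcohol C–O bond is not broken, so the (S) lactate centre is retained.

Step 12
Reactants: 21 per-benzylated ester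
Product: 22 (1R,2R,3S,4S)-3-{[(1S)-1-carboxy-2-(3,4-dihydroxyphenyl)ethoxy]carbonyl}-4-(3,4-dihydroxyphenyl)-2-(4-hydroxyphenyl)cyclobutane-1-carboxylic acid (target)
Conditions: H2 (1 atm), 10% Pd/C, EtOAc/MeOH, rt
Reagents that add atoms: none
Why: Catalytic hydrogenolysis removes five benzyl ethers and two benzyl esters; the lactate C–O bond is not benzylic, the cyclobutane survives at 1 atm, and no stereocentre is involved.

**Compound list**
1 | catechol | Oc1ccccc1O | starting material
2 | pyruvic acid | CC(=O)C(=O)O | starting material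
3 | L-DOPA, (2S)-2-amino-3-(3,4-dihydroxyphenyl)propanoic acid | N[C@@H](Cc1ccc(O)c(O)c1)C(=O)O | intermediate
4 | 3-(3,4-dihydroxyphenyl)-2-oxopropanoic acid | O=C(Cc1ccc(O)c(O)c1)C(=O)O | intermediate
5 | (S)-danshensu, (2S)-3-(3,4-dihydroxyphenyl)-2-hydroxypropanoic acid | O[C@@H](Cc1ccc(O)c(O)c1)C(=O)O | intermediate
6 | benzyl (2S)-3-[3,4-bis(benzyloxy)phenyl]-2-hydroxypropanoate | O[C@@H](Cc1ccc(OCc2ccccc2)c(OCc2ccccc2)c1)C(=O)OCc1ccccc1 | intermediate
7 | 4-iodophenol | Oc1ccc(I)cc1 | starting material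
8 | acrylic acid | C=CC(=O)O | starting material
9 | (E)-4-hydroxycinnamic acid | OC(=O)/C=C/c1ccc(O)cc1 | intermediate
10 | benzyl (2E)-3-[4-(benzyloxy)phenyl]prop-2-enoate | O=C(/C=C/c1ccc(OCc2ccccc2)cc1)OCc1ccccc1 | intermediate
11 | 1,2-bis(benzyloxy)benzene | c1ccc(cc1)COc1ccccc1OCc1ccccc1 | intermediate
12 | 3,4-bis(benzyloxy)benzaldehyde | O=Cc1ccc(OCc2ccccc2)c(OCc2ccccc2)c1 | intermediate
13 | allyl glycinate (prop-2-en-1-yl 2-aminoacetate) | NCC(=O)OCC=C | starting material
14 | allyl N-[(E)-3,4-bis(benzyloxy)benzylidene]glycinate | C=CCOC(=O)C/N=C/c1ccc(OCc2ccccc2)c(OCc2ccccc2)c1 | intermediate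
15 | 2-allyl 4-benzyl (2S,3S,4R,5R)-5-[3,4-bis(benzyloxy)phenyl]-3-[4-(benzyloxy)phenyl]pyrrolidine-2,4-dicarboxylate | O=C(OCc1ccccc1)[C@@H]1[C@@H](c2ccc(OCc3ccccc3)cc2)[C@@H](C(=O)OCC=C)N[C@H]1c1ccc(OCc2ccccc2)c(OCc2ccccc2)c1 | intermediate
16 | 2-allyl 4-benzyl (2S,3S,4R,5R)-5-[3,4-bis(benzyloxy)phenyl]-3-[4-(benzyloxy)phenyl]-1-nitrosopyrrolidine-2,4-dicarboxylate | O=C(OCc1ccccc1)[C@@H]1[C@@H](c2ccc(OCc3ccccc3)cc2)[C@@H](C(=O)OCC=C)N(N=O)[C@H]1c1ccc(OCc2ccccc2)c(OCc2ccccc2)c1 | intermediate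
17 | 1,1-diazene (N-nitrene) of pyrrolidine 15 | O=C(OCc1ccccc1)[C@@H]1[C@@H](c2ccc(OCc3ccccc3)cc2)[C@@H](C(=O)OCC=C)[N+](=[N-])[C@H]1c1ccc(OCc2ccccc2)c(OCc2ccccc2)c1 | intermediate
18 | 1-allyl 3-benzyl (1R,2R,3R,4S)-2-[3,4-bis(benzyloxy)phenyl]-4-[4-(benzyloxy)phenyl]cyclobutane-1,3-dicarboxylate | O=C(OCc1ccccc1)[C@@H]1[C@@H](c2ccc(OCc3ccccc3)cc2)[C@@H](C(=O)OCC=C)[C@H]1c1ccc(OCc2ccccc2)c(OCc2ccccc2)c1 | intermediate
19 | 1-allyl 3-benzyl (1S,2R,3R,4S)-2-[3,4-bis(benzyloxy)phenyl]-4-[4-(benzyloxy)phenyl]cyclobutane-1,3-dicarboxylate | O=C(OCc1ccccc1)[C@@H]1[C@@H](c2ccc(OCc3ccccc3)cc2)[C@H](C(=O)OCC=C)[C@H]1c1ccc(OCc2ccccc2)c(OCc2ccccc2)c1 | intermediate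
20 | (1S,2R,3R,4S)-3-[(benzyloxy)carbonyl]-2-[3,4-bis(benzyloxy)phenyl]-4-[4-(benzyloxy)phenyl]cyclobutane-1-carboxylic acid | O=C(OCc1ccccc1)[C@@H]1[C@@H](c2ccc(OCc3ccccc3)cc2)[C@H](C(=O)O)[C@H]1c1ccc(OCc2ccccc2)c(OCc2ccccc2)c1 | intermediate
21 | 1-benzyl 3-[(2S)-1-(benzyloxy)-3-[3,4-bis(benzyloxy)phenyl]-1-oxopropan-2-yl] (1R,2R,3S,4S)-4-[3,4-bis(benzyloxy)phenyl]-2-[4-(benzyloxy)phenyl]cyclobutane-1,3-dicarboxylate | O=C(OCc1ccccc1)[C@@H]1[C@@H](c2ccc(OCc3ccccc3)cc2)[C@H](C(=O)O[C@@H](Cc2ccc(OCc3ccccc3)c(OCc3ccccc3)c2)C(=O)OCc2ccccc2)[C@H]1c1ccc(OCc2ccccc2)c(OCc2ccccc2)c1 | intermediate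
22 | (1R,2R,3S,4S)-3-{[(1S)-1-carboxy-2-(3,4-dihydroxyphenyl)ethoxy]carbonyl}-4-(3,4-dihydroxyphenyl)-2-(4-hydroxyphenyl)cyclobutane-1-carboxylic acid | O=C(O)[C@@H]1[C@@H](c2ccc(O)cc2)[C@H](C(=O)O[C@@H](Cc2ccc(O)c(O)c2)C(=O)O)[C@H]1c1ccc(O)c(O)c1 | target

**Totals**
Total step count: 12. Longest linear sequence: 8 steps (steps 5, 6, 7, 8, 9, 10, 11, 12 from catechol; equally 3, 4, 7–12 from 4-iodophenol).

**Three steps most likely to fail**

Step 8 (the proposed new step). The nitrosamine oxygen may be too weakly nucleophilic to engage B2cat2, or boron may only coordinate or cause denitrosation. The fallback uses known chemistry, sets out from 15 and comes back at 18. It replaces reductive deoxygenation by oxidative nitrogen transfer: PhI(OH)OTs and H2NCO2NH4 in CF3CH2OH at 80 °C generate an iodonitrene that N-aminates 15 and gives the same 1,1-diazene 17, which contracts to 18 with retention. It makes no compound outside the list: none F0.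

Step 7. An electron-rich cinnamate is a sluggish dipolarophile, and exo selectivity and enantioselectivity on it are not assured. The fallback sets out from 10 and 14 and comes back at 19. It lets alkene geometry and the common endo preference, instead of an exo preference, place the two aryl groups cis. Photoisomerise 10 (fac-Ir(ppy)3, blue light, MeCN) to benzyl (2Z)-3-[4-(benzyloxy)phenyl]prop-2-enoate F1. Run an endo-selective cycloaddition of 14 with F1 (AgOAc, chiral ferrocenyl aminophosphine ligand, Et3N, toluene) to the all-cis pyrrolidine 2-allyl 4-benzyl (2S,3S,4S,5R)-5-[3,4-bis(benzyloxy)phenyl]-3-[4-(benzyloxy)phenyl]pyrrolidine-2,4-dicarboxylate F2. Contract F2 with PhI(OH)OTs and H2NCO2NH4 in CF3CH2OH through the all-cis 1,1-diazene F3 to the all-cis cyclobutane 1-allyl 3-benzyl (1R,2R,3S,4S)-2-[3,4-bis(benzyloxy)phenyl]-4-[4-(benzyloxy)phenyl]cyclobutane-1,3-dicarboxylate F4. Then t-Bu-P4 in THF epimerises both ester carbons, each flanked by two cis aryl groups, to give 19.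

Step 1. The three-enzyme cascade must cope with air-sensitive catechol intermediates and needs a dehydrogenase that accepts keto acid 4. The fallback sets out from 11 and comes back at 6, replacing biocatalysis by chiral-pool epoxide opening. Brominate 11 (NBS, MeCN) to 4-bromo-1,2-bis(benzyloxy)benzene F5. Convert F5 to the Grignard reagent (Mg, THF) and open purchased methyl (2S)-oxirane-2-carboxylate (COC(=O)[C@@H]1CO1) at C3 with CuI (10 mol %) at −40 °C to give methyl (2S)-3-[3,4-bis(benzyloxy)phenyl]-2-hydroxypropanoate F6; the C2 configuration is untouched. Transesterify F6 with BnOH and Ti(OiPr)4 (5 mol %) at 100 °C to give 6.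

**Further compounds**
F0 | step 8 | none | none
F1 | step 7 | benzyl (2Z)-3-[4-(benzyloxy)phenyl]prop-2-enoate | O=C(/C=C\c1ccc(OCc2ccccc2)cc1)OCc1ccccc1
F2 | step 7 | 2-allyl 4-benzyl (2S,3S,4S,5R)-5-[3,4-bis(benzyloxy)phenyl]-3-[4-(benzyloxy)phenyl]pyrrolidine-2,4-dicarboxylate | O=C(OCc1ccccc1)[C@H]1[C@@H](c2ccc(OCc3ccccc3)cc2)[C@@H](C(=O)OCC=C)N[C@H]1c1ccc(OCc2ccccc2)c(OCc2ccccc2)c1
F3 | step 7 | all-cis 1,1-diazene (N-nitrene of F2) | O=C(OCc1ccccc1)[C@H]1[C@@H](c2ccc(OCc3ccccc3)cc2)[C@@H](C(=O)OCC=C)[N+](=[N-])[C@H]1c1ccc(OCc2ccccc2)c(OCc2ccccc2)c1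
F4 | step 7 | 1-allyl 3-benzyl (1R,2R,3S,4S)-2-[3,4-bis(benzyloxy)phenyl]-4-[4-(benzyloxy)phenyl]cyclobutane-1,3-dicarboxylate | O=C(OCc1ccccc1)[C@H]1[C@@H](c2ccc(OCc3ccccc3)cc2)[C@@H](C(=O)OCC=C)[C@H]1c1ccc(OCc2ccccc2)c(OCc2ccccc2)c1
F5 | step 1 | 4-bromo-1,2-bis(benzyloxy)benzene | Brc1ccc(OCc2ccccc2)c(OCc2ccccc2)c1
F6 | step 1 | methyl (2S)-3-[3,4-bis(benzyloxy)phenyl]-2-hydroxypropanoate | O[C@@H](Cc1ccc(OCc2ccccc2)c(OCc2ccccc2)c1)C(=O)OC
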